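Readings and results are calculated for an exercise; noise was put on by code.

Let us begin with the easy case: two species that turn into each other and are equally favoured end as equal parts of the pair, and that is the zero of our scale. All amounts here are parts of the substrate charged.

| flask | substrate | remark | time |
|---|---|---|---|
| alpha | 0.0020 M | the very flask that is asked about, followed so far |  |
| eta | 0.0040 M | run made earlier |  |
| flask | 0.0020 M |  | 10 h |

| run | time / h | target / % | isomer of the product / % | substrate / % |
|---|---|---|---|---|
| alpha | 0.667 | 4 | 46 | 49 |
| alpha | 1.33 | 7 | 71 | 23 |
| alpha | 2.00 | 8 | 84 | 9 |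
| alpha | 3.00 | 7 | 91 | 2 |
| alpha | 4.00 | 6 | 95 | 2 |
| alpha | 5.00 | 6 | 92 | 1 |
| eta | 0.500 | 9 | 70 | 21 |
| eta | 0.833 | 8 | 86 | 9 |
| eta | 1.33 | 9 | 92 | 3 |
| eta | 2.00 | 7 | 95 | 1 |
| eta | 3.00 | 5 | 93 | 0 |
| eta | 5.00 | 7 | 91 | 2 |
| eta | 8.00 | 4 | 95 | 0 |

(readings scatter by 1.5 percentage points)



1. the target standing at 10 h, as a percentage of the substrate charged
2. the isomer of the product standing at 10 h, as a percentage of the substrate charged

The bench rule says the last reading shows the end. Applied to each run, it gives target over target plus isomer of 6.12% in the alpha run and 4.04% in the eta run. The rule stops working here: these last target readings stand a factor of 1.50 apart, a gap of 2 percentage points against a scatter of 1.5 points.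

So we pool the 7 readings from 3.00 h in alpha and 2.00 h in eta, where substrate reads 2% or less, wagering that the charge does not move the pair. Target averages 6.00% and isomer 93.1%, about 15.5 to one, far from our zero. This gives 6.05% as a reading for the end share, the target's part of the pair once the pair stops moving, the mark of thermodynamic control. We therefore commit to 6.05% target and 94.0% isomer at the asked time.

The forecast stands lower on target than our reckoning, at 4.5% with 95.5% isomer, weighing slow leakage against a plateau, and says that “the scatter can't separate these”.

The flask gives 6.41% target and 93.6% isomer, so the forecast holds within its margin. Target stands at 6.40% after 5.00 h and 6.41% after 100 h, a plateau.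

    substrate + 2 target → 3 target (k = 7840 L² mol⁻² s⁻¹)
    substrate → target (k = 2.40 × 10⁻⁴ s⁻¹)
    target ⇌ isomer of the product (K = 14.6, k = 0.00926 s⁻¹)

The pair's relaxation half-life by its own step, both ways together, is 1.17 min, short against 10 h. A neighbour flask charged with 8.0 × 10⁻⁴ M of substrate, read at the same time, is put by the end share at 6.05% target. It holds 6.41% target and 93.6% isomer, with 0.0092% substrate left.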